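**Plan**
Retrosynthesis: the C2 acetate and the free acid are set last; C12–C13 is cut (Negishi coupling), then C8=C17 (Wittig), then C3–C4 and C2–O of ring A in one operation, then C9–C11 and C10–C1, which leads back to (1R,5R)-verbenone.
Enabling feature: ring B (C5–C10) with the C8 carbonyl carbon, the C10 methyl and the gem-dimethyl carbon C4 make up the ten carbons of verbenone; its cyclobutane bond C7–C4, α to the C8 carbonyl, is a latent tertiary C4 cation sitting beside an allyl group on C10.
Forward: allyl is added to C10 and CH2CO2Me to C9 on the pinane ketone (ring B is present from the start); acid-induced cyclobutane fragmentation with cation–olefin closure then forms ring A as a trans-decalin carrying 2α-OAc.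
The chain is completed by C8 methylenation, reduction to the C12 alcohol, iodination and Negishi coupling with methyl (E)-3-iodobut-2-enoate; C2 is inverted by oxidation and hydride reduction, followed by saponification and acetylation.
Stereochemistry: C5 comes from verbenone; C10 from conjugate addition anti to the gem-dimethyl bridge (which also fixes the trans ring fusion); C9 by equilibration next to the C8 ketone; C2 by equatorial hydride attack on the 2-ketone; 13E from the vinyl iodide.

Key step: step 3

Remark: labdane numbering is used for all atoms, also in the pinane intermediates (C8 = carbonyl carbon, C7 = bridgehead next to it, C4 = gem-dimethyl carbon, C6 = CH2 bridge); enantiomerically enriched (1R,5R)-verbenone, allylmagnesium chloride in THF and methyl (E)-3-iodobut-2-enoate are assumed to be purchasable.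

**Route**

Step 1
Reactants: 1 (1R,5R)-(+)-verbenone; 2 allylmagnesium chloride
Product: 3 (1R,4S,5S)-4-allyl-4,6,6-trimethyl-2-(trimethylsilyloxy)bicyclo[3.1.1]hept-2-ene
Conditions: CH2=CHCH2MgCl, CuBr·SMe2 (1.1 equiv), Me3SiCl, THF, −78 °C; Et3N, cold aq. NaHCO3
Reagents that add atoms: allylmagnesium chloride (2) C=CC[Mg]Cl; chlorotrimethylsilane C[Si](C)(C)Cl
Why: Copper-mediated conjugate addition of an allylcopper reagent accelerated by Me3SiCl (which suppresses the 1,2-addition usual for allyl Grignard reagents) should deliver allyl to C10 from the face anti to the gem-dimethyl bridge, setting the quaternary C10 with its methyl syn to C4, and the enolate is kept as the silyl enol ether.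

Step 2
Reactants: 3 (1R,4S,5S)-4-allyl-4,6,6-trimethyl-2-(trimethylsilyloxy)bicyclo[3.1.1]hept-2-ene; 4 methyl bromoacetate
Product: 6 methyl 2-[(1R,3S,4S,5S)-4-allyl-4,6,6-trimethyl-2-oxobicyclo[3.1.1]heptan-3-yl]acetate, via lithium enolate 5 (not isolated)
Conditions: MeLi, THF, 0 °C; then DMPU, BrCH2CO2Me, −78 → 0 °C
Reagents that add atoms: methyl bromoacetate (4) COC(=O)CBr
Why: Regiospecific enolate generation from the silyl enol ether with MeLi followed by enolate alkylation with the activated bromide should form C9–C11, the electrophile entering anti to the gem-dimethyl bridge (cis to the allyl group), which gives a provisional C9 configuration that is corrected by equilibration in steps 3 and 4.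

Step 3
Reactants: 6 methyl 2-[(1R,3S,4S,5S)-4-allyl-4,6,6-trimethyl-2-oxobicyclo[3.1.1]heptan-3-yl]acetate
Product: 7 methyl 2α-acetoxy-8-oxo-13,14,15,16,17-pentanorlabdan-12-oate
Conditions: BF3·OEt2 (3 equiv), AcOH, 0 °C → rt
Reagents that add atoms: acetic acid CC(=O)O
Why: Proposed new method: BF3 bound to the C8 carbonyl should ionise the strained C7–C4 cyclobutane bond to a boron enolate and the tertiary C4 cation, which the terminal alkene carbon C3 of the C10 allyl group attacks in a 6-endo-trig closure through a chair (5-exo would need a primary cation), after which acetic acid captures C2 and protonates the enolate. The closest known reactions are the Lewis-acid cleavage of pinane-type cyclobutyl ketones at the gem-dimethyl carbon with acetate capture and the cyclisation of a tertiary cation onto a terminal vinyl group with solvent trapping; running both in one flask is the untested part. Ring A can only close trans-fused, because C4 on C5 and C1 on C10 are trans on ring B as fixed in step 1. The new C2 stereocentre should arise by anti addition across the alkene, acetate entering equatorially (2α) since the axial β trajectory is blocked by the C10 and C4 methyl groups. The step needs cyclisation to win over proton loss or acetate capture at C4, and both of these are reversible under BF3·OEt2/AcOH and should drain into the cyclised acetate. C9, now α to an enolisable ketone, should equilibrate through the C8=C9 enol to the equatorial 9β chain.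

Step 4
Reactants: 7 methyl 2α-acetoxy-8-oxo-13,14,15,16,17-pentanorlabdan-12-oate
Product: 8 methyl 2α-hydroxy-8-oxo-13,14,15,16,17-pentanorlabdan-12-oate
Conditions: NaOMe (0.2 equiv), MeOH, rt
Reagents that add atoms: none
Why: Methoxide transesterification (Zemplén-type deacetylation) frees the 2α-alcohol while reversible enolisation completes the equilibration of C9 to the equatorial 9β chain (9α-H), the configuration favoured both by axial protonation anti to the C10 methyl and by thermodynamics, and the methyl ester is unchanged in methanol.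

Step 5
Reactants: 8 methyl 2α-hydroxy-8-oxo-13,14,15,16,17-pentanorlabdan-12-oate
Product: 9 methyl 2α-hydroxy-13,14,15,16-tetranorlabd-8(17)-en-12-oate
Conditions: Ph3PCH3Br, KN(SiMe3)2 (4 equiv each), THF, 0 → 50 °C
Reagents that add atoms: methyltriphenylphosphonium bromide C[P+](c1ccccc1)(c1ccccc1)c1ccccc1.[Br-]
Why: Wittig methylenation, in which the non-stabilised ylide should attack the C8 ketone much faster than the methyl ester, the free hydroxyl is merely deprotonated by the excess ylide, and C9 already sits in its favoured configuration so the basic medium has nothing to erode.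

Step 6
Reactants: 9 methyl 2α-hydroxy-13,14,15,16-tetranorlabd-8(17)-en-12-oate
Product: 10 13,14,15,16-tetranorlabd-8(17)-ene-2α,12-diol
Conditions: LiAlH4, THF, 0 °C
Reagents that add atoms: none
Why: Hydride reduction of the ester to the primary alcohol with LiAlH4, which leaves the 1,1-disubstituted alkene and all stereocentres untouched.

Step 7
Reactants: 10 13,14,15,16-tetranorlabd-8(17)-ene-2α,12-diol
Product: 11 12-iodo-13,14,15,16-tetranorlabd-8(17)-en-2α-ol
Conditions: I2, PPh3, imidazole, CH2Cl2, 0 °C
Reagents that add atoms: iodine II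
Why: Appel-type iodination (PPh3/I2/imidazole) should convert only the primary alcohol by backside displacement of its alkoxyphosphonium ion, because the backside (axial, β) trajectory at the secondary C2 carbinol is blocked by the C10 and C4 methyl groups.

Step 8
Reactants: 11 12-iodo-13,14,15,16-tetranorlabd-8(17)-en-2α-ol
Product: 12 12-iodo-13,14,15,16-tetranorlabd-8(17)-en-2-one
Conditions: Dess–Martin periodinane, CH2Cl2, rt
Reagents that add atoms: none
Why: Dess–Martin oxidation of the secondary alcohol under neutral conditions that spare the primary iodide and the exocyclic alkene, erasing the C2 stereocentre on purpose so that it can be reset in step 10.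

Step 9
Reactants: 12 12-iodo-13,14,15,16-tetranorlabd-8(17)-en-2-one; 13 methyl (E)-3-iodobut-2-enoate
Product: 15 methyl 2-oxolabda-8(17),13E-dien-15-oate, via alkylzinc iodide 14 (not isolated)
Conditions: Zn dust, LiCl, THF, 40 °C; decant from excess Zn; then 13, Pd(PPh3)4 (5 mol%), THF, rt → 45 °C
Reagents that add atoms: methyl (E)-3-iodobut-2-enoate (13) C/C(I)=C\C(=O)OC
Why: Negishi sp3–sp2 cross-coupling, in which zinc insertion into the primary iodide gives an alkylzinc iodide that tolerates the ketone and the coupling with the vinyl iodide under zerovalent palladium catalysis proceeds with retention of alkene geometry, so the 13E double bond is taken over from the reagent.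

Step 10
Reactants: 15 methyl 2-oxolabda-8(17),13E-dien-15-oate
Product: 16 methyl 2β-hydroxylabda-8(17),13E-dien-15-oate
Conditions: NaBH4, MeOH, −20 → 0 °C
Reagents that add atoms: none
Why: Borohydride reduction of the ketone, where axial (β-face) approach to C2 is blocked by the two syn-axial methyl groups on C10 and C4, so hydride should enter equatorially from the α face and give the axial 2β-alcohol, while the β,β-disubstituted enoate is not reduced by NaBH4 at this temperature.

Step 11
Reactants: 16 methyl 2β-hydroxylabda-8(17),13E-dien-15-oate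
Product: 17 2β-hydroxylabda-8(17),13E-dien-15-oic acid
Conditions: LiOH, THF/MeOH/H2O, 40 °C; then 1 M HCl
Reagents that add atoms: lithium hydroxide [Li+].[OH-]
Why: Saponification of the methyl ester with LiOH, which should be safe because no stereocentre is base-labile at this stage and the conjugated trisubstituted alkene keeps its geometry under these mild conditions.

Step 12
Reactants: 17 2β-hydroxylabda-8(17),13E-dien-15-oic acid
Product: 19 2β-acetoxylabda-8(17),13E-dien-15-oic acid, via mixed anhydride 18 (not isolated)
Conditions: Ac2O, DMAP, pyridine, rt; then H2O/THF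
Reagents that add atoms: acetic anhydride CC(=O)OC(C)=O
Why: DMAP-catalysed acetylation of the hindered axial alcohol, in which the carboxyl group is also acetylated to the mixed anhydride that water then cleaves at its more electrophilic acetyl carbonyl to return the free acid.

**Compound list**
1 | (1R,5R)-(+)-verbenone | CC1=CC(=O)[C@@H]2C[C@H]1C2(C)C | starting material
2 | allylmagnesium chloride | C=CC[Mg]Cl | starting material
3 | (1R,4S,5S)-4-allyl-4,6,6-trimethyl-2-(trimethylsilyloxy)bicyclo[3.1.1]hept-2-ene (allyl anti to the gem-dimethyl bridge) | C[Si](C)(C)OC1=C[C@@](C)(CC=C)[C@H]2C[C@@H]1C2(C)C | intermediate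
4 | methyl bromoacetate | COC(=O)CBr | starting material
5 | lithium (1R,4S,5S)-4-allyl-4,6,6-trimethylbicyclo[3.1.1]hept-2-en-2-olate | [Li]OC1=C[C@@](C)(CC=C)[C@H]2C[C@@H]1C2(C)C | intermediate
6 | methyl 2-[(1R,3S,4S,5S)-4-allyl-4,6,6-trimethyl-2-oxobicyclo[3.1.1]heptan-3-yl]acetate (ester chain cis to allyl, anti to the gem-dimethyl bridge) | O=C1[C@@H](CC(=O)OC)[C@@](C)(CC=C)[C@H]2C[C@@H]1C2(C)C | intermediate
7 | methyl 2α-acetoxy-8-oxo-13,14,15,16,17-pentanorlabdan-12-oate (5α-H, 9α-H, 10β-CH3) | O=C1CC[C@H]2C(C)(C)C[C@H](OC(C)=O)C[C@]2(C)[C@H]1CC(=O)OC | intermediate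
8 | methyl 2α-hydroxy-8-oxo-13,14,15,16,17-pentanorlabdan-12-oate | O=C1CC[C@H]2C(C)(C)C[C@H](O)C[C@]2(C)[C@H]1CC(=O)OC | intermediate
9 | methyl 2α-hydroxy-13,14,15,16-tetranorlabd-8(17)-en-12-oate | C=C1CC[C@H]2C(C)(C)C[C@H](O)C[C@]2(C)[C@H]1CC(=O)OC | intermediate
10 | 13,14,15,16-tetranorlabd-8(17)-ene-2α,12-diol | C=C1CC[C@H]2C(C)(C)C[C@H](O)C[C@]2(C)[C@H]1CCO | intermediate
11 | 12-iodo-13,14,15,16-tetranorlabd-8(17)-en-2α-ol | C=C1CC[C@H]2C(C)(C)C[C@H](O)C[C@]2(C)[C@H]1CCI | intermediate
12 | 12-iodo-13,14,15,16-tetranorlabd-8(17)-en-2-one | C=C1CC[C@H]2C(C)(C)CC(=O)C[C@]2(C)[C@H]1CCI | intermediate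
13 | methyl (E)-3-iodobut-2-enoate | C/C(I)=C\C(=O)OC | starting material
14 | (2-oxo-13,14,15,16-tetranorlabd-8(17)-en-12-yl)zinc iodide | C=C1CC[C@H]2C(C)(C)CC(=O)C[C@]2(C)[C@H]1CC[Zn]I | intermediate
15 | methyl 2-oxolabda-8(17),13E-dien-15-oate | C=C1CC[C@H]2C(C)(C)CC(=O)C[C@]2(C)[C@H]1CC/C(C)=C/C(=O)OC | intermediate
16 | methyl 2β-hydroxylabda-8(17),13E-dien-15-oate | C=C1CC[C@H]2C(C)(C)C[C@@H](O)C[C@]2(C)[C@H]1CC/C(C)=C/C(=O)OC | intermediate
17 | 2β-hydroxylabda-8(17),13E-dien-15-oic acid | C=C1CC[C@H]2C(C)(C)C[C@@H](O)C[C@]2(C)[C@H]1CC/C(C)=C/C(=O)O | intermediate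
18 | acetic 2β-acetoxylabda-8(17),13E-dien-15-oic anhydride | C=C1CC[C@H]2C(C)(C)C[C@@H](OC(C)=O)C[C@]2(C)[C@H]1CC/C(C)=C/C(=O)OC(C)=O | intermediate
19 | (2R,5S,9S,10S)-2-acetoxylabda-8(17),13E-dien-15-oic acid (2β-acetoxy) | C=C1CC[C@H]2C(C)(C)C[C@@H](OC(C)=O)C[C@]2(C)[C@H]1CC/C(C)=C/C(=O)O | target

**Step count**
Total: 12 steps. Longest linear sequence: 12 steps (1 → 19).

**Steps most likely to fail**

1. Step 3. The C4 cation may lose a proton or take up acetate faster than it alkylates the unactivated vinyl group, a 1,2-hydride shift from C5 may erase that centre, or the C2 cation may eliminate instead of being captured. The fallback sets out from 6 and returns at 8, and splits the cascade into its two known halves. Treating 6 with Ac2O, BF3·OEt2 and Zn(OAc)2 at rt, the established opening of pinane-type cyclobutyl ketones, should give the monocyclic enol acetate carrying a 2-acetoxyprop-2-yl group on C5 F1. Exposing F1 to AcOH with BF3·OEt2 should then re-ionise only the tertiary acetate and close ring A onto the allyl group with acetate capture, a standard cation–olefin cyclisation, giving methyl 2α,8-diacetoxy-9-epi-13,14,15,16,17-pentanorlabd-7-en-12-oate F2. NaOMe in MeOH cleaves both acetates, releases the C8 ketone and equilibrates C9, which delivers 8.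

2. Step 1. The allyl nucleophile may add 1,2 to the carbonyl instead of reaching the fully substituted β-carbon C10. The fallback sets out from 1 and returns at 3, and uses the 1,2-addition on purpose. Allylmagnesium chloride without copper (THF, −78 °C) should add to the C8 carbonyl anti to the gem-dimethyl bridge and give the tertiary dienol 2-allyl-4,6,6-trimethylbicyclo[3.1.1]hept-3-en-2-ol F3. KH and 18-crown-6 in THF then trigger the anionic oxy-Cope rearrangement, which moves the allyl group suprafacially to C10 on the same face and gives the potassium enolate of 4-allyl-4,6,6-trimethylbicyclo[3.1.1]heptan-2-one F4. Quenching with Me3SiCl gives 3.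

3. Step 2. C-alkylation at the enolate carbon beside the new quaternary centre may be slow, so that proton transfer to the bromoacetate or O-alkylation takes over. The fallback sets out from 3 and returns at 6, and replaces the enolate by a more nucleophilic metalated hydrazone. K2CO3 in MeOH converts 3 into the ketone 4-allyl-4,6,6-trimethylbicyclo[3.1.1]heptan-2-one F5, and condensation with Me2NNH2 (EtOH, cat. AcOH, reflux) gives its N,N-dimethylhydrazone F6. Deprotonation with LiN(i-Pr)2 in THF at 0 °C (only C9 can be deprotonated, C7 being a bridgehead) and alkylation with methyl bromoacetate at −78 °C, again anti to the gem-dimethyl bridge, gives the C9-alkylated hydrazone F7. Hydrolysis with aqueous CuCl2 in THF at pH 7 gives 6.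

**Further compounds**
F1 | step 3 | methyl 2-[2-acetoxy-5-(2-acetoxypropan-2-yl)-6-allyl-6-methylcyclohex-2-en-1-yl]acetate (configurations at C5, C9 and C10 as in 6) | CC(=O)OC1=CC[C@@H](C(C)(C)OC(C)=O)[C@](C)(CC=C)[C@@H]1CC(=O)OC
F2 | step 3 | methyl 2α,8-diacetoxy-9-epi-13,14,15,16,17-pentanorlabd-7-en-12-oate | CC(=O)OC1=CC[C@H]2C(C)(C)C[C@H](OC(C)=O)C[C@]2(C)[C@@H]1CC(=O)OC
F3 | step 1 | 2-allyl-4,6,6-trimethylbicyclo[3.1.1]hept-3-en-2-ol (allyl anti to the gem-dimethyl bridge) | CC1=C[C@](O)(CC=C)[C@@H]2C[C@H]1C2(C)C
F4 | step 1 | potassium enolate of 4-allyl-4,6,6-trimethylbicyclo[3.1.1]heptan-2-one | [K]OC1=C[C@@](C)(CC=C)[C@H]2C[C@@H]1C2(C)C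
F5 | step 2 | 4-allyl-4,6,6-trimethylbicyclo[3.1.1]heptan-2-one (allyl anti to the gem-dimethyl bridge) | O=C1C[C@@](C)(CC=C)[C@H]2C[C@@H]1C2(C)C
F6 | step 2 | N,N-dimethylhydrazone of 4-allyl-4,6,6-trimethylbicyclo[3.1.1]heptan-2-one | CN(C)N=C1C[C@@](C)(CC=C)[C@H]2C[C@@H]1C2(C)C
F7 | step 2 | N,N-dimethylhydrazone of 6 | CN(C)N=C1[C@@H](CC(=O)OC)[C@@](C)(CC=C)[C@H]2C[C@@H]1C2(C)C
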